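**Plan**

- The target is an achiral para-substituted phenol ester, and its benzene ring, the only ring, is built rather than bought.
- Retrosynthetically the phenol is taken back to a 4-substituted cyclohex-2-enone. The phenolic carbon C1 and the para carbon C4 carrying the CH2CH2O arm correspond to the carbonyl carbon and C4 of that enone.
- The enone is cut at its C2=C3 double bond and its C4–C5 single bond, giving methyl vinyl ketone and 4-oxobutyl hexatriacontanoate. The aldehyde α-carbon becomes C4 and the ketone carbon becomes C1, so the 1,4 pattern follows from connectivity.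
- The aldehyde is cut at the ester C–O bond to hexatriacontanoic acid and butane-1,4-diol, with one oxidation-level adjustment.
- Forward: the ester is made first, the alcohol is oxidised, one Michael–aldol annulation closes the six-membered carbocycle, and dehydrogenation gives the arene.
- Stereochemistry: the target has no stereocentre; the single stereocentre of the cyclohexenone forms racemic and is erased on aromatisation.

Key step: step 3

Remark: hexatriacontanoic acid is taken as purchasable from lipid suppliers, and all C36 compounds are assumed to need warm (30–50 °C) aromatic or chlorinated solvents to stay in solution.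

**Route**

Step 1
Reactants: 1 hexatriacontanoic acid; 2 butane-1,4-diol (10 equiv)
Product: 3 4-hydroxybutyl hexatriacontanoate
Conditions: DIC (1.2 equiv), DMAP (0.1 equiv), THF–CHCl3, 45 °C
Reagents that add atoms: none
Why: Steglich esterification, in which the carbodiimide-activated acid is intercepted by a large excess of the symmetrical diol so that mono-acylation should dominate and the water-soluble surplus diol is washed away.

Step 2
Reactants: 3 4-hydroxybutyl hexatriacontanoate
Product: 4 4-oxobutyl hexatriacontanoate
Conditions: TEMPO (0.1 equiv), PhI(OAc)2 (1.2 equiv), CH2Cl2, 30 °C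
Reagents that add atoms: none
Why: Oxoammonium-mediated (TEMPO/PhI(OAc)2) oxidation of a primary alcohol should stop at the aldehyde under anhydrous conditions and leaves the ester untouched.

Step 3
Reactants: 4 4-oxobutyl hexatriacontanoate; 5 methyl vinyl ketone (but-3-en-2-one)
Product: 9 2-(4-oxocyclohex-2-en-1-yl)ethyl hexatriacontanoate (racemic), via pyrrolidine enamine 6 (not isolated), via keto-aldehyde 7 (not isolated), via aldol 8 (not isolated)
Conditions: pyrrolidine (1.05 equiv), 4 Å MS, toluene, 0 °C to rt; then 5 (1.1 equiv), 0 to 40 °C; then AcOH–NaOAc–H2O, 80 °C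
Reagents that add atoms: none
Why: Pyrrolidine condenses with aldehyde 4 to the enamine 6, whose nucleophilic carbon (the former aldehyde α-carbon) adds to the β-carbon of 5 in a Stork enamine Michael addition, and buffered hydrolysis of the adduct returns pyrrolidine and the 1,5-keto-aldehyde 7. In the same pyrrolidinium acetate buffer the methyl carbon of the ketone attacks the aldehyde carbonyl in a 6-(enolexo)-exo-trig aldol closure to 8, and E1cB loss of water gives the conjugated enone 9; the closest known reaction type is the amine-mediated Robinson annulation of α-monosubstituted aldehydes with methyl vinyl ketone to 4-substituted cyclohex-2-enones. One ring, the six-membered carbocycle, is closed, with one C–C single bond (C4–C5) and one C=C bond (C2=C3) formed. The only new stereocentre, the ring carbon bearing the acyloxyethyl arm, arises racemic with no controlling element and needs none, because it becomes sp2 in step 4. The step needs mono-alkylation and a single aldol mode: the first should be secured by the 1:1 stoichiometry and the lower reactivity of the more substituted enamine left after the first addition, the second by the fact that only attack of the methyl carbon gives a six-membered ring, every other enol–carbonyl pairing in 7 leading to a four-membered one. The ester is separated from both reacting centres by two methylene groups and should be inert to the amine and to the acetate buffer at these temperatures.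

Step 4
Reactants: 9 2-(4-oxocyclohex-2-en-1-yl)ethyl hexatriacontanoate
Product: 11 2-(4-hydroxyphenyl)ethyl hexatriacontanoate, via cyclohexadienone tautomer 10 (not isolated)
Conditions: Pd(O2CCF3)2 (5 mol%), 2-(dimethylamino)pyridine (10 mol%), TsOH·H2O (20 mol%), O2 (1 atm), DMSO–PhCl, 80 °C
Reagents that add atoms: none
Why: Aerobic dehydrogenation catalysed by divalent palladium, in which palladation of 9 at the α′-carbon and β-hydride elimination give the cross-conjugated dienone 10 that tautomerises irreversibly to the phenol while O2 returns zerovalent palladium to the divalent state; this is the known oxidative aromatisation of 4-substituted cyclohexenones, the ester is inert, and chlorobenzene is added only to keep the wax in solution.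

**Compound list**

1 | hexatriacontanoic acid | CCCCCCCCCCCCCCCCCCCCCCCCCCCCCCCCCCCC(=O)O | starting material
2 | butane-1,4-diol | OCCCCO | starting material
3 | 4-hydroxybutyl hexatriacontanoate | CCCCCCCCCCCCCCCCCCCCCCCCCCCCCCCCCCCC(=O)OCCCCO | intermediate
4 | 4-oxobutyl hexatriacontanoate | CCCCCCCCCCCCCCCCCCCCCCCCCCCCCCCCCCCC(=O)OCCCC=O | intermediate
5 | methyl vinyl ketone (but-3-en-2-one) | CC(=O)C=C | starting material
6 | (E)-4-(pyrrolidin-1-yl)but-3-en-1-yl hexatriacontanoate | CCCCCCCCCCCCCCCCCCCCCCCCCCCCCCCCCCCC(=O)OCC/C=C/N1CCCC1 | intermediate
7 | 3-formyl-6-oxoheptyl hexatriacontanoate (racemic) | CCCCCCCCCCCCCCCCCCCCCCCCCCCCCCCCCCCC(=O)OCCC(C=O)CCC(C)=O | intermediate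
8 | 2-(2-hydroxy-4-oxocyclohexyl)ethyl hexatriacontanoate (racemic mixture of diastereomers) | CCCCCCCCCCCCCCCCCCCCCCCCCCCCCCCCCCCC(=O)OCCC1CCC(=O)CC1O | intermediate
9 | 2-(4-oxocyclohex-2-en-1-yl)ethyl hexatriacontanoate (racemic) | CCCCCCCCCCCCCCCCCCCCCCCCCCCCCCCCCCCC(=O)OCCC1CCC(=O)C=C1 | intermediate
10 | 2-(4-oxocyclohexa-2,5-dien-1-yl)ethyl hexatriacontanoate | CCCCCCCCCCCCCCCCCCCCCCCCCCCCCCCCCCCC(=O)OCCC1C=CC(=O)C=C1 | intermediate
11 | 2-(4-hydroxyphenyl)ethyl hexatriacontanoate | CCCCCCCCCCCCCCCCCCCCCCCCCCCCCCCCCCCC(=O)OCCc1ccc(O)cc1 | target

**Count**

Total steps: 4. Longest linear sequence: 4 steps (1 → 3 → 4 → 9 → 11).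

**Steps most likely to fail**

Step 3. The adduct could add to a second molecule of 5, the enamine could condense with unreacted aldehyde, 5 could polymerise, and pyrrolidine could slowly aminolyse the ester. The fallback reverses the donor and acceptor roles; it sets out from 4 and comes back to the route at 7, which closes through 8 to 9. Aldehyde 4 would be α-methylenated with aqueous formaldehyde under catalytic pyrrolidine and propionic acid in toluene–iPrOH at 45 °C to give 3-formylbut-3-en-1-yl hexatriacontanoate F1. tert-Butyl acetoacetate, used in slight excess, would add as a stabilised enolate to this enal under catalytic Et3N in THF at rt to give tert-butyl 2-acetyl-4-formyl-6-(hexatriacontanoyloxy)hexanoate F2. TsOH·H2O in toluene at 100 °C should cleave the tert-butyl ester to 2-acetyl-4-formyl-6-(hexatriacontanoyloxy)hexanoic acid F3, which decarboxylates to 7. Under the same acid 7 should cyclise and dehydrate to 9.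

Step 4. The waxy substrate could separate from the DMSO-rich medium, the catalyst could aggregate to palladium black before turnover is complete, and the reaction could stall. The fallback replaces catalytic dehydrogenation by halogenation and elimination; it sets out from 9 and comes back at 10, which tautomerises to 11. α′-Bromination with PhNMe3Br3 in THF at 0 °C should give 2-(5-bromo-4-oxocyclohex-2-en-1-yl)ethyl hexatriacontanoate F4. Heating with Li2CO3 and LiBr in DMF at 110 °C should eliminate hydrogen bromide to give 10 and hence the phenol.

Step 1. Statistical double acylation of the diol and sluggish coupling of the sparingly soluble acid could lower the throughput. The fallback replaces statistical control by a protecting group; it sets out from 1 and comes back at 3. Acid 1 would be esterified with commercial 4-(benzyloxy)butan-1-ol (1.1 equiv; DIC, DMAP, CHCl3, 45 °C) to give 4-(benzyloxy)butyl hexatriacontanoate F5. Hydrogenolysis (H2, Pd/C (palladium on carbon), THF–EtOAc, 40 °C) should then free the alcohol 3.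

**Further compounds**

F1 | step 3 | 3-formylbut-3-en-1-yl hexatriacontanoate | CCCCCCCCCCCCCCCCCCCCCCCCCCCCCCCCCCCC(=O)OCCC(=C)C=O
F2 | step 3 | tert-butyl 2-acetyl-4-formyl-6-(hexatriacontanoyloxy)hexanoate (mixture of diastereomers) | CCCCCCCCCCCCCCCCCCCCCCCCCCCCCCCCCCCC(=O)OCCC(C=O)CC(C(C)=O)C(=O)OC(C)(C)C
F3 | step 3 | 2-acetyl-4-formyl-6-(hexatriacontanoyloxy)hexanoic acid (mixture of diastereomers) | CCCCCCCCCCCCCCCCCCCCCCCCCCCCCCCCCCCC(=O)OCCC(C=O)CC(C(C)=O)C(=O)O
F4 | step 4 | 2-(5-bromo-4-oxocyclohex-2-en-1-yl)ethyl hexatriacontanoate (mixture of diastereomers) | CCCCCCCCCCCCCCCCCCCCCCCCCCCCCCCCCCCC(=O)OCCC1CC(Br)C(=O)C=C1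
F5 | step 1 | 4-(benzyloxy)butyl hexatriacontanoate | CCCCCCCCCCCCCCCCCCCCCCCCCCCCCCCCCCCC(=O)OCCCCOCc1ccccc1
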